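A direct plan would build the symmetric chain first: a boron-templated double aldol condensation would give the tetra-O-benzyl dienedione A1,
hydrogenation the diketone A2, two successive reductions the meso syn-diol A3, and acetylation and debenzylation the meso bis-catechol diacetate A4;
only then would one catechol ring be O-methylated.
Weakest would be that final mono-O-methylation: it would have to tell two enantiotopic rings apart far from C3 and C5, it alone would fix the absolute configuration, and no reagent or enzyme is known to do so.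
Next would be the half-reduction of A2 to the hydroxy ketone, which would have to be stopped at partial conversion and recycled.
Last, the alkene hydrogenation would have to spare four benzyl ethers that a second hydrogenolysis removes later, which would add length without complexity.

The route disconnects C4–C5 (chain numbered from the guaiacyl end) and treats both carbinol carbons as carbon–boron stereocentres, exploiting the C4 methylene that lies between C3 and C5 and the fact that the guaiacyl and catechol rings sit on separate three-carbon arms. An enantioenriched 1,2-bis(boronic ester) carrying the guaiacyl arm (C3 set by catalytic diboration) is homologated at its primary boron by a sparteine-derived α-lithiated benzoate carrying the catechol arm. One 1,2-metallate shift joins the arms and sets C5 under reagent control; oxidation gives the syn-diol. The rings differ from the start, so no ring has to be chosen late, no diketone is reduced, and one hydrogenolysis suffices.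

Key step: step 7

Assumption: the (S,S) enantiomer of the TADDOL-derived phosphonite is taken to give the (S)-bis(boronate) 8 from alkene 7; if its sense were the opposite, the (R,R) ligand would be used and nothing else would change.

Step 1
Reactants: 1 methyl 3-(3,4-dihydroxyphenyl)propanoate
Product: 2 methyl 3-(2,2-diphenyl-1,3-benzodioxol-5-yl)propanoate
Conditions: Ph2CCl2 (1.2 equiv), neat, 170 °C, N2 stream
Reagents that add atoms: dichlorodiphenylmethane, ClC(Cl)(c1ccccc1)c1ccccc1
Why: Ketalisation of a catechol with a gem-dichloride (two successive substitutions at the benzhydrylic carbon, driven by loss of HCl) should give the diphenylmethylene ketal, which has no C–H next to oxygen and so should later survive sec-butyllithium; no stereocentre is formed.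

Step 2
Reactants: 2 methyl 3-(2,2-diphenyl-1,3-benzodioxol-5-yl)propanoate
Product: 3 3-(2,2-diphenyl-1,3-benzodioxol-5-yl)propan-1-ol
Conditions: LiAlH4, THF, 0 °C to rt; aqueous NaOH work-up
Reagents that add atoms: none
Why: Ester reduction by lithium aluminium hydride (two hydride transfers via the aldehyde) should give the primary alcohol and leave the diaryl ketal, which has no reducible group, untouched.

Step 3
Reactants: 3 3-(2,2-diphenyl-1,3-benzodioxol-5-yl)propan-1-ol
Product: 4 3-(2,2-diphenyl-1,3-benzodioxol-5-yl)propyl 2,4,6-triisopropylbenzoate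
Conditions: 2,4,6-triisopropylbenzoic acid, PPh3, DIAD, THF, 0 °C to rt
Reagents that add atoms: 2,4,6-triisopropylbenzoic acid, CC(C)c1cc(C(C)C)c(C(=O)O)c(C(C)C)c1
Why: Mitsunobu esterification, in which the phosphonium-activated primary alcohol is displaced by the hindered carboxylate, should give the bulky benzoate that directs α-lithiation, resists attack at its carbonyl and later serves as the leaving group.

Step 4
Reactants: 5 [4-(benzyloxy)-3-methoxyphenyl]methanol
Product: 6 1-(benzyloxy)-4-(chloromethyl)-2-methoxybenzene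
Conditions: SOCl2, DMF (cat.), CH2Cl2, 0 °C to rt; concentrated and used directly
Reagents that add atoms: thionyl chloride, O=S(Cl)Cl
Why: Deoxychlorination through the chlorosulfite should be fast for this electron-rich benzylic alcohol, and the labile chloride is carried on without purification.

Step 5
Reactants: 6 1-(benzyloxy)-4-(chloromethyl)-2-methoxybenzene
Product: 7 4-[4-(benzyloxy)-3-methoxyphenyl]but-1-ene
Conditions: allylMgBr (Et2O), THF, 0 °C to rt
Reagents that add atoms: allylmagnesium bromide, C=CC[Mg]Br
Why: Uncatalysed SN2 coupling of a benzylic chloride with an allyl Grignard reagent should give the homoallyl arene (C1–C4 of the chain), the aryl ethers being inert.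

Step 6
Reactants: 7 4-[4-(benzyloxy)-3-methoxyphenyl]but-1-ene
Product: 8 2,2'-{(2S)-4-[4-(benzyloxy)-3-methoxyphenyl]butane-1,2-diyl}bis(4,4,5,5-tetramethyl-1,3,2-dioxaborolane)
Conditions: Pt(dba)3 [tris(dibenzylideneacetone)platinum] (1 mol%), (S,S)-3,5-diisopropylphenyl-TADDOL phenylphosphonite (1.2 mol%), B2pin2 (1.05 equiv), THF, 60 °C
Reagents that add atoms: bis(pinacolato)diboron, CC1(C)OB(OC1(C)C)B1OC(C)(C)C(C)(C)O1
Why: Platinum-catalysed enantioselective alkene 1,2-diboration (oxidative addition of the B–B bond to zerovalent platinum, face-selective insertion of the monosubstituted alkene, reductive elimination) adds both borons syn to one face, so the chiral phosphonite sets C3 as a C–B stereocentre under catalyst control.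

Step 7
Reactants: 4 3-(2,2-diphenyl-1,3-benzodioxol-5-yl)propyl 2,4,6-triisopropylbenzoate; 8 2,2'-{(2S)-4-[4-(benzyloxy)-3-methoxyphenyl]butane-1,2-diyl}bis(4,4,5,5-tetramethyl-1,3,2-dioxaborolane)
Product: 12 (3R,5S)-1-[4-(benzyloxy)-3-methoxyphenyl]-7-(2,2-diphenyl-1,3-benzodioxol-5-yl)heptane-3,5-diol, via (R)-α-lithiated benzoate 9 (not isolated), via lithium boronate complex 10 (not isolated), via (3R,5S)-1,3-bis(boronic ester) 11 (not isolated)
Conditions: 4 (1.25 equiv), s-BuLi (1.2 equiv), (+)-sparteine (1.25 equiv), Et2O, −78 °C, 5 h; 8 (1.0 equiv), −78 °C, 1 h; then 35 °C, 16 h; then 2 M aq NaOH, 30% aq H2O2, THF, 0 °C to rt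
Reagents that add atoms: hydrogen peroxide, OO
Why: Lithiation–borylation, a sparteine-mediated Hoppe-type deprotonation coupled to a Matteson-type 1,2-metallate rearrangement: sec-butyllithium·(+)-sparteine should remove the pro-R hydrogen of the OCH2 group of 4 to give the configurationally stable (R)-carbenoid 9, which should add with retention to the less hindered primary boron of 8 to give ate complex 10. On warming, the C4 methylene migrates from boron to C5 anti to the departing triisopropylbenzoate, with inversion at C5, so the C4–C5 bond and the C5–B stereocentre of 11 arise in one stereospecific event, and no ring is closed. The closest known reaction type is the regioselective homologation of enantioenriched 1,2-bis(boronic esters) at the primary boron by lithiated benzoates or carbamates. C5 is controlled only by the sparteine enantiomer and C3 only by the diboration catalyst of step 6, so the syn relation and the absolute sense are independent of the remote ring substituents, and alkaline peroxide then replaces both borons by hydroxyl with retention to give (3R,5S)-12. The step needs site selectivity between the two borons, secured by the steric difference between the CH2–B and CH–B centres and by keeping 9 in only slight excess, and a clean lithiation, secured by a ketal without C–H next to oxygen on the lithiated arm while the benzyl ether sits on the boron partner and never meets sec-butyllithium. Minor enantiomers of either partner should end mainly in the anti diol, a diastereomer removable by chromatography, so the enantiomeric purity of 12 should exceed that of either partner.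

Step 8
Reactants: 12 (3R,5S)-1-[4-(benzyloxy)-3-methoxyphenyl]-7-(2,2-diphenyl-1,3-benzodioxol-5-yl)heptane-3,5-diol
Product: 13 (3R,5S)-1-[4-(benzyloxy)-3-methoxyphenyl]-7-(2,2-diphenyl-1,3-benzodioxol-5-yl)heptane-3,5-diyl diacetate
Conditions: Ac2O (3 equiv), pyridine, DMAP (cat.), CH2Cl2, 0 °C to rt
Reagents that add atoms: acetic anhydride, CC(=O)OC(C)=O
Why: DMAP-catalysed O-acylation of both secondary alcohols breaks no C–O bond at C3 or C5 and leaves the benzyl ether and the ketal untouched.

Step 9
Reactants: 13 (3R,5S)-1-[4-(benzyloxy)-3-methoxyphenyl]-7-(2,2-diphenyl-1,3-benzodioxol-5-yl)heptane-3,5-diyl diacetate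
Product: 14 (3R,5S)-7-(3,4-dihydroxyphenyl)-1-(4-hydroxy-3-methoxyphenyl)heptane-3,5-diyl diacetate
Conditions: H2 (1 atm), Pd(OH)2/C (20%), EtOAc–MeOH, rt; filtered and concentrated under argon
Reagents that add atoms: none
Why: Catalytic hydrogenolysis of benzylic C–O bonds should remove the benzyl ether as toluene and the diphenylmethylene ketal as diphenylmethane under neutral conditions, while the acetates, which are not benzylic, and both stereocentres are not affected.

Compound list
1 | methyl 3-(3,4-dihydroxyphenyl)propanoate | COC(=O)CCc1ccc(O)c(O)c1 | starting material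
2 | methyl 3-(2,2-diphenyl-1,3-benzodioxol-5-yl)propanoate | COC(=O)CCc1ccc2OC(c3ccccc3)(c3ccccc3)Oc2c1 | intermediate
3 | 3-(2,2-diphenyl-1,3-benzodioxol-5-yl)propan-1-ol | OCCCc1ccc2OC(c3ccccc3)(c3ccccc3)Oc2c1 | intermediate
4 | 3-(2,2-diphenyl-1,3-benzodioxol-5-yl)propyl 2,4,6-triisopropylbenzoate | CC(C)c1cc(C(C)C)c(C(=O)OCCCc2ccc3OC(c4ccccc4)(c4ccccc4)Oc3c2)c(C(C)C)c1 | intermediate
5 | [4-(benzyloxy)-3-methoxyphenyl]methanol | COc1cc(CO)ccc1OCc1ccccc1 | starting material
6 | 1-(benzyloxy)-4-(chloromethyl)-2-methoxybenzene | COc1cc(CCl)ccc1OCc1ccccc1 | intermediate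
7 | 4-[4-(benzyloxy)-3-methoxyphenyl]but-1-ene | COc1cc(CCC=C)ccc1OCc1ccccc1 | intermediate
8 | 2,2'-{(2S)-4-[4-(benzyloxy)-3-methoxyphenyl]butane-1,2-diyl}bis(4,4,5,5-tetramethyl-1,3,2-dioxaborolane) | COc1cc(CC[C@H](CB2OC(C)(C)C(C)(C)O2)B2OC(C)(C)C(C)(C)O2)ccc1OCc1ccccc1 | intermediate
9 | (1R)-1-lithio-3-(2,2-diphenyl-1,3-benzodioxol-5-yl)propyl 2,4,6-triisopropylbenzoate, as its (+)-sparteine complex | [Li][C@H](CCc1ccc2OC(c3ccccc3)(c3ccccc3)Oc2c1)OC(=O)c1c(C(C)C)cc(C(C)C)cc1C(C)C | intermediate
10 | lithium {(2S)-4-[4-(benzyloxy)-3-methoxyphenyl]-2-(4,4,5,5-tetramethyl-1,3,2-dioxaborolan-2-yl)butyl}{(1R)-3-(2,2-diphenyl-1,3-benzodioxol-5-yl)-1-[(2,4,6-triisopropylbenzoyl)oxy]propyl}(pinacolato)borate | [Li+].COc1cc(CC[C@H](C[B-]2(OC(C)(C)C(C)(C)O2)[C@H](CCc2ccc3OC(c4ccccc4)(c4ccccc4)Oc3c2)OC(=O)c2c(C(C)C)cc(C(C)C)cc2C(C)C)B2OC(C)(C)C(C)(C)O2)ccc1OCc1ccccc1 | intermediate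
11 | 2,2'-{(3R,5S)-1-[4-(benzyloxy)-3-methoxyphenyl]-7-(2,2-diphenyl-1,3-benzodioxol-5-yl)heptane-3,5-diyl}bis(4,4,5,5-tetramethyl-1,3,2-dioxaborolane) | COc1cc(CC[C@H](C[C@H](CCc2ccc3OC(c4ccccc4)(c4ccccc4)Oc3c2)B2OC(C)(C)C(C)(C)O2)B2OC(C)(C)C(C)(C)O2)ccc1OCc1ccccc1 | intermediate
12 | (3R,5S)-1-[4-(benzyloxy)-3-methoxyphenyl]-7-(2,2-diphenyl-1,3-benzodioxol-5-yl)heptane-3,5-diol | COc1cc(CC[C@H](C[C@H](CCc2ccc3OC(c4ccccc4)(c4ccccc4)Oc3c2)O)O)ccc1OCc1ccccc1 | intermediate
13 | (3R,5S)-1-[4-(benzyloxy)-3-methoxyphenyl]-7-(2,2-diphenyl-1,3-benzodioxol-5-yl)heptane-3,5-diyl diacetate | COc1cc(CC[C@H](C[C@H](CCc2ccc3OC(c4ccccc4)(c4ccccc4)Oc3c2)OC(C)=O)OC(C)=O)ccc1OCc1ccccc1 | intermediate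
14 | (3R,5S)-7-(3,4-dihydroxyphenyl)-1-(4-hydroxy-3-methoxyphenyl)heptane-3,5-diyl diacetate | COc1cc(CC[C@H](C[C@H](CCc2ccc(O)c(O)c2)OC(C)=O)OC(C)=O)ccc1O | target

Total step count: 9. Longest linear sequence: 6 steps (steps 1, 2, 3, 7, 8, 9 or steps 4, 5, 6, 7, 8, 9).

Steps most likely to fail

1. Step 7 (key step). The carbenoid may add to the secondary boron or homologate the product a second time, the hindered ate complex may rearrange slowly, or the benzodioxole ring may be lithiated in competition with the OCH2 group. The fallback builds C4–C5 by an aldol reaction and sets C3 by 1,3-syn reduction; it sets out from 3 and 7 and returns at 12. Swern oxidation of 3 would give 3-(2,2-diphenyl-1,3-benzodioxol-5-yl)propanal F1. Wacker oxidation of 7 (PdCl2, CuCl, O2, DMF–H2O) would give 4-[4-(benzyloxy)-3-methoxyphenyl]butan-2-one F2. The diisopinocampheylboron enolate of F2 (Ipc2BCl, Et3N, the reagent enantiomer chosen for attack on the Re face of F1) would add to F1 to give (5S)-1-[4-(benzyloxy)-3-methoxyphenyl]-7-(2,2-diphenyl-1,3-benzodioxol-5-yl)-5-hydroxyheptan-3-one F3. Narasaka–Prasad reduction (Et2BOMe, NaBH4, THF–MeOH, −78 °C) would then set C3 syn to C5 and give 12.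

2. Step 6. Facial selectivity in the alkene insertion may be insufficient or turnover slow, which would lower the enantiomeric purity of 8 and raise the share of anti diol later. The fallback sets C3 with a chiral base instead of a chiral catalyst and brings in C4 as a one-carbon diboron unit; it sets out from 7 and returns at 8. Lemieux–Johnson cleavage with reductive work-up (OsO4 cat., NaIO4; then NaBH4) would give 3-[4-(benzyloxy)-3-methoxyphenyl]propan-1-ol F4. Mitsunobu esterification as in step 3 would give 3-[4-(benzyloxy)-3-methoxyphenyl]propyl 2,4,6-triisopropylbenzoate F5. Lithiation with s-BuLi/(−)-sparteine (Et2O, −78 °C), borylation with bis(pinacolatoboryl)methane, CH2(Bpin)2, and 1,2-migration of the CH2B group would give 8 with the (S) configuration. In this variant the benzyl ether would be exposed to the base, so s-BuLi would be kept as the limiting reagent.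

3. Step 9. Hydrogenolysis of the diaryl ketal, whose two C–O bonds sit at a hindered quaternary carbon, may stay incomplete, or the free catechol may be oxidised by air during a long reaction. The fallback removes the ketal by acidolysis and the benzyl ether by hydrogenolysis; it sets out from 13 and returns at 14. Aqueous trifluoroacetic acid in CH2Cl2 at 0 °C to rt would hydrolyse the ketal to (3R,5S)-1-[4-(benzyloxy)-3-methoxyphenyl]-7-(3,4-dihydroxyphenyl)heptane-3,5-diyl diacetate F6 and benzophenone. A short hydrogenolysis (H2, Pd/C, EtOAc) would then remove the single benzyl group and give 14.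

Further compounds
F1 | step 7 | 3-(2,2-diphenyl-1,3-benzodioxol-5-yl)propanal | O=CCCc1ccc2OC(c3ccccc3)(c3ccccc3)Oc2c1
F2 | step 7 | 4-[4-(benzyloxy)-3-methoxyphenyl]butan-2-one | COc1cc(CCC(C)=O)ccc1OCc1ccccc1
F3 | step 7 | (5S)-1-[4-(benzyloxy)-3-methoxyphenyl]-7-(2,2-diphenyl-1,3-benzodioxol-5-yl)-5-hydroxyheptan-3-one | COc1cc(CCC(=O)C[C@H](CCc2ccc3OC(c4ccccc4)(c4ccccc4)Oc3c2)O)ccc1OCc1ccccc1
F4 | step 6 | 3-[4-(benzyloxy)-3-methoxyphenyl]propan-1-ol | COc1cc(CCCO)ccc1OCc1ccccc1
F5 | step 6 | 3-[4-(benzyloxy)-3-methoxyphenyl]propyl 2,4,6-triisopropylbenzoate | COc1cc(CCCOC(=O)c2c(C(C)C)cc(C(C)C)cc2C(C)C)ccc1OCc1ccccc1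
F6 | step 9 | (3R,5S)-1-[4-(benzyloxy)-3-methoxyphenyl]-7-(3,4-dihydroxyphenyl)heptane-3,5-diyl diacetate | COc1cc(CC[C@H](C[C@H](CCc2ccc(O)c(O)c2)OC(C)=O)OC(C)=O)ccc1OCc1ccccc1
A1 | direct plan | (1E,6E)-1,7-bis[3,4-bis(benzyloxy)phenyl]hepta-1,6-diene-3,5-dione | O=C(/C=C/c1ccc(OCc2ccccc2)c(OCc2ccccc2)c1)CC(=O)/C=C/c1ccc(OCc2ccccc2)c(OCc2ccccc2)c1
A2 | direct plan | 1,7-bis[3,4-bis(benzyloxy)phenyl]heptane-3,5-dione | O=C(CCc1ccc(OCc2ccccc2)c(OCc2ccccc2)c1)CC(=O)CCc1ccc(OCc2ccccc2)c(OCc2ccccc2)c1
A3 | direct plan | meso-(3R,5S)-1,7-bis[3,4-bis(benzyloxy)phenyl]heptane-3,5-diol | C(c1ccccc1)Oc1cc(CC[C@H](C[C@H](CCc2ccc(OCc3ccccc3)c(OCc3ccccc3)c2)O)O)ccc1OCc1ccccc1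
A4 | direct plan | meso-(3R,5S)-1,7-bis(3,4-dihydroxyphenyl)heptane-3,5-diyl diacetate | Oc1cc(CC[C@H](C[C@H](CCc2ccc(O)c(O)c2)OC(C)=O)OC(C)=O)ccc1O
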